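With the chain numbered from the lactone carbonyl (C1) to the furyl CH2 (C15), the oxygen-bearing carbons C4, C5 and C8 of the oxolane–γ-lactone core and the C9=C10 alkene lie where a homofarnesyl chain carries its C4=C5 and C8=C9 alkenes. The route therefore cuts C4–O (lactone), C8–O (oxolane) and the C9=C10 unsaturation back to an acyclic (4R,5R)-epoxy tert-butyl ester that already holds the furan. One selenium-triggered cascade passes through an epoxonium ion, closes both rings, inverts C4, relays chirality to quaternary C8 and leaves a C9 selenide; selenoxide elimination then reveals the E alkene. A single Sharpless epoxidation provides all the asymmetry.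

Key step: step 8

Remark on the chemistry: the C1–C15 numbering above is used for every compound, and the allylic bromide 2 and the furylmethyl chloride 4 are taken to be made fresh and used at once.

Step 1
Reactants: 1 (2E,6E)-farnesol
Product: 2 (2E,6E)-farnesyl bromide
Conditions: PBr3 (0.4 equiv), Et2O, −10 → 0 °C
Reagents that add atoms: phosphorus tribromide, BrP(Br)Br
Why: Bromination of a primary allylic alcohol through its phosphite ester goes by SN2 at low temperature, so the alkene neither shifts nor loses its E geometry.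

Step 2
Reactants: 3 furan-3-ylmethanol
Product: 4 3-(chloromethyl)furan
Conditions: SOCl2, pyridine, Et2O, 0 °C
Reagents that add atoms: thionyl chloride, O=S(Cl)Cl
Why: Chlorodehydroxylation through the chlorosulfite, with pyridine taking up the acid so that the furan is not exposed to HCl.

Step 3
Reactants: 4 3-(chloromethyl)furan; 2 (2E,6E)-farnesyl bromide
Product: 6 3-[(3E,7E)-4,8,12-trimethyltrideca-3,7,11-trien-1-yl]furan, via (furan-3-ylmethyl)magnesium chloride 5 (not isolated)
Conditions: Mg, THF, rt (slow addition of 4); then 2, Li2CuCl4 (3 mol %), THF, 0 °C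
Reagents that add atoms: none
Why: Magnesium insertion gives the furylmethyl Grignard reagent, and its Kochi-type copper-catalysed coupling with a primary allylic bromide is known to go at the α carbon with retention of alkene geometry, forming C14–C15.

Step 4
Reactants: 6 3-[(3E,7E)-4,8,12-trimethyltrideca-3,7,11-trien-1-yl]furan
Product: 7 (2E,6E,10E)-13-(furan-3-yl)-2,6,10-trimethyltrideca-2,6,10-trien-1-ol
Conditions: SeO2 (0.2 equiv), salicylic acid (0.1 equiv), t-BuOOH (3 equiv), CH2Cl2, 0 °C → rt, stopped at partial conversion with recovery of 6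
Reagents that add atoms: tert-butyl hydroperoxide, CC(C)(C)OO (oxygen passed on through catalytic selenium dioxide, O=[Se]=O)
Why: Riley–Sharpless allylic oxidation (ene reaction, then [2,3]-shift) prefers the most accessible trisubstituted alkene and, at a gem-dimethyl end, the methyl trans to the chain, so the terminal E-CH2OH should form while the furan is left alone.

Step 5
Reactants: 7 (2E,6E,10E)-13-(furan-3-yl)-2,6,10-trimethyltrideca-2,6,10-trien-1-ol
Product: 8 [(2R,3R)-3-[(3E,7E)-10-(furan-3-yl)-3,7-dimethyldeca-3,7-dien-1-yl]-2-methyloxiran-2-yl]methanol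
Conditions: Ti(OiPr)4 (10 mol %), D-(−)-diethyl tartrate (12 mol %), anhydrous t-BuOOH, 4 Å MS, CH2Cl2, −20 °C
Reagents that add atoms: tert-butyl hydroperoxide, CC(C)(C)OO
Why: Katsuki–Sharpless asymmetric epoxidation acts only on the alkene bound through the allylic alkoxide (C4=C5), and D-(−)-tartrate delivers oxygen to the face that gives the (2R,3R)-epoxy alcohol of an (E)-2-methyl-2-alken-1-ol, which sets C4 and C5.

Step 6
Reactants: 8 [(2R,3R)-3-[(3E,7E)-10-(furan-3-yl)-3,7-dimethyldeca-3,7-dien-1-yl]-2-methyloxiran-2-yl]methanol; 9 (tert-butoxycarbonylmethylene)triphenylphosphorane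
Product: 11 tert-butyl (2E)-3-[(2R,3R)-3-[(3E,7E)-10-(furan-3-yl)-3,7-dimethyldeca-3,7-dien-1-yl]-2-methyloxiran-2-yl]prop-2-enoate, via epoxy aldehyde 10 (not isolated)
Conditions: Dess–Martin periodinane (1.3 equiv), pyridine, CH2Cl2, 0 °C → rt; then 9 (2 equiv), rt
Reagents that add atoms: (tert-butoxycarbonylmethylene)triphenylphosphorane (9), CC(C)(C)OC(=O)C=P(c1ccccc1)(c1ccccc1)c1ccccc1
Why: Dess–Martin oxidation gives the epoxy aldehyde, which has no α-hydrogen and cannot epimerise, and the stabilised ylide then adds in the same flask in an E-selective Wittig olefination that brings in C1 and C2.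

Step 7
Reactants: 11 tert-butyl (2E)-3-[(2R,3R)-3-[(3E,7E)-10-(furan-3-yl)-3,7-dimethyldeca-3,7-dien-1-yl]-2-methyloxiran-2-yl]prop-2-enoate
Product: 12 tert-butyl 3-[(2R,3R)-3-[(3E,7E)-10-(furan-3-yl)-3,7-dimethyldeca-3,7-dien-1-yl]-2-methyloxiran-2-yl]propanoate
Conditions: 2-nitrobenzenesulfonylhydrazide (5 equiv), Et3N, CH2Cl2, rt
Reagents that add atoms: none
Why: Diimide reduction (concerted syn transfer of H2) takes the disubstituted enoate alkene far faster than trisubstituted alkenes or the furan and cannot open the vinyl epoxide, which hydride or metal-catalysed reductions would endanger.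

Step 8
Reactants: 12 tert-butyl 3-[(2R,3R)-3-[(3E,7E)-10-(furan-3-yl)-3,7-dimethyldeca-3,7-dien-1-yl]-2-methyloxiran-2-yl]propanoate; 13 N-(phenylseleno)phthalimide
Product: 16 (5S)-5-[(2R,5R)-5-[(1S,4E)-7-(furan-3-yl)-4-methyl-1-(phenylselanyl)hept-4-en-1-yl]-5-methyloxolan-2-yl]-5-methyloxolan-2-one, via seleniranium ion 14 (not isolated), via bicyclic epoxonium ion 15 (not isolated)
Conditions: 13 (1.05 equiv, in portions), (CF3)2CHOH–CH2Cl2 (4:1), 4 Å MS, −10 → 0 °C
Reagents that add atoms: N-(phenylseleno)phthalimide (13), O=C1c2ccccc2C(=O)N1[Se]c1ccccc1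
Why: Proposed new method: HFIP-activated 13 should transfer PhSe+ reversibly to the trisubstituted alkenes; only the C8–C9 seleniranium ion 14 has an oxygen within reach, and the epoxide oxygen attacks its tertiary carbon C8 anti to selenium (5-exo) to close the oxolane as the 1-oxoniabicyclo[3.1.0]hexane ion 15. The tert-butyl ester carbonyl then opens 15 at the tertiary C4 from the backside (5-exo) and the tert-butyl group leaves as isobutene, which closes the γ-lactone. The closest known reaction type is the bromonium- or phenylselenenyl-initiated alkene–epoxide cascade through epoxonium ions in fluorinated alcohols, ended by a tert-butyl ester or carbonate, together with classical phenylselenoetherification. C5 keeps its C–O bond (R), C4 becomes S by inversion of the (4R) epoxide carbon, C9 (S) follows from anti addition across the E alkene, and C8 (R) should be fixed when 15 forms, because the endo methyl on C4 leaves room on its own face only for the C8 methyl and sends the branched C9 to the far face. The step needs site selectivity among two alkenes and the furan, expected from reversible selenium transfer with irreversible capture only where a 5-exo oxygen waits, and facial selectivity at C8, which rests on the epoxide configuration and is the untested part.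

Step 9
Reactants: 16 (5S)-5-[(2R,5R)-5-[(1S,4E)-7-(furan-3-yl)-4-methyl-1-(phenylselanyl)hept-4-en-1-yl]-5-methyloxolan-2-yl]-5-methyloxolan-2-one
Product: 18 (5S)-5-[(2R,5R)-5-[(1E,4E)-7-(furan-3-yl)-4-methylhepta-1,4-dien-1-yl]-5-methyloxolan-2-yl]-5-methyloxolan-2-one, via C9 selenoxide 17 (not isolated)
Conditions: mCPBA (1.05 equiv), CH2Cl2, −78 °C; then Et3N, −78 °C → rt
Reagents that add atoms: none
Why: Selenium is oxidised at −78 °C much faster than the alkene or the furan, and the selenoxide undergoes syn elimination on warming, where quaternary C8 leaves only a C10 hydrogen to be removed and the cyclic transition state places C8 and C11 apart, giving the E C9=C10 alkene.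

Compound list
1 | (2E,6E)-farnesol | CC(C)=CCC/C(C)=C/CC/C(C)=C/CO | starting material
2 | (2E,6E)-farnesyl bromide | CC(C)=CCC/C(C)=C/CC/C(C)=C/CBr | intermediate
3 | furan-3-ylmethanol | OCc1ccoc1 | starting material
4 | 3-(chloromethyl)furan | ClCc1ccoc1 | intermediate
5 | (furan-3-ylmethyl)magnesium chloride | Cl[Mg]Cc1ccoc1 | intermediate
6 | 3-[(3E,7E)-4,8,12-trimethyltrideca-3,7,11-trien-1-yl]furan | CC(C)=CCC/C(C)=C/CC/C(C)=C/CCc1ccoc1 | intermediate
7 | (2E,6E,10E)-13-(furan-3-yl)-2,6,10-trimethyltrideca-2,6,10-trien-1-ol | OC/C(C)=C/CC/C(C)=C/CC/C(C)=C/CCc1ccoc1 | intermediate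
8 | [(2R,3R)-3-[(3E,7E)-10-(furan-3-yl)-3,7-dimethyldeca-3,7-dien-1-yl]-2-methyloxiran-2-yl]methanol | OC[C@@]1(C)O[C@@H]1CC/C(C)=C/CC/C(C)=C/CCc1ccoc1 | intermediate
9 | (tert-butoxycarbonylmethylene)triphenylphosphorane | CC(C)(C)OC(=O)C=P(c1ccccc1)(c1ccccc1)c1ccccc1 | starting material
10 | (2S,3R)-3-[(3E,7E)-10-(furan-3-yl)-3,7-dimethyldeca-3,7-dien-1-yl]-2-methyloxirane-2-carbaldehyde (same spatial arrangement as 8) | O=C[C@@]1(C)O[C@@H]1CC/C(C)=C/CC/C(C)=C/CCc1ccoc1 | intermediate
11 | tert-butyl (2E)-3-[(2R,3R)-3-[(3E,7E)-10-(furan-3-yl)-3,7-dimethyldeca-3,7-dien-1-yl]-2-methyloxiran-2-yl]prop-2-enoate | CC(C)(C)OC(=O)/C=C/[C@@]1(C)O[C@@H]1CC/C(C)=C/CC/C(C)=C/CCc1ccoc1 | intermediate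
12 | tert-butyl 3-[(2R,3R)-3-[(3E,7E)-10-(furan-3-yl)-3,7-dimethyldeca-3,7-dien-1-yl]-2-methyloxiran-2-yl]propanoate, the (4R,5R)-epoxy ester | CC(C)(C)OC(=O)CC[C@@]1(C)O[C@@H]1CC/C(C)=C/CC/C(C)=C/CCc1ccoc1 | intermediate
13 | N-(phenylseleno)phthalimide | O=C1c2ccccc2C(=O)N1[Se]c1ccccc1 | starting material
14 | C8–C9 Se-phenylseleniranium ion of 12, selenium on the face opposite to the incoming epoxide oxygen | CC(C)(C)OC(=O)CC[C@@]1(C)O[C@@H]1CC[C@@]2(C)[C@H](CC/C(C)=C/CCc3ccoc3)[Se+]2c4ccccc4 | intermediate
15 | 1-oxoniabicyclo[3.1.0]hexane (epoxonium) ion with O+ bonded to C4, C5 and C8 and PhSe on C9 | CC(C)(C)OC(=O)CC[C@]1(C)[C@H]2CC[C@](C)([C@H](CC/C(C)=C/CCc3ccoc3)[Se]c3ccccc3)[O+]12 | intermediate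
16 | (5S)-5-[(2R,5R)-5-[(1S,4E)-7-(furan-3-yl)-4-methyl-1-(phenylselanyl)hept-4-en-1-yl]-5-methyloxolan-2-yl]-5-methyloxolan-2-one | C/C(=C\CCc1ccoc1)CC[C@H]([Se]c1ccccc1)[C@@]1(C)CC[C@H]([C@]2(C)CCC(=O)O2)O1 | intermediate
17 | selenoxide of 16 (mixture at selenium) | C/C(=C\CCc1ccoc1)CC[C@H]([Se](=O)c1ccccc1)[C@@]1(C)CC[C@H]([C@]2(C)CCC(=O)O2)O1 | intermediate
18 | (5S)-5-[(2R,5R)-5-[(1E,4E)-7-(furan-3-yl)-4-methylhepta-1,4-dien-1-yl]-5-methyloxolan-2-yl]-5-methyloxolan-2-one, CNP0387598.1 | C/C(=C\CCc1ccoc1)C/C=C/[C@@]1(C)CC[C@H]([C@]2(C)CCC(=O)O2)O1 | target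

Total step count: 9.
Longest linear sequence: 8 steps (1 → 2 → 6 → 7 → 8 → 11 → 12 → 16 → 18; the branch from 3 is equally long).

Steps most likely to fail

Step 8 (the proposed cascade).
- What may go wrong: the two faces of the C8=C9 alkene may not be told apart well enough when the epoxonium ion forms, so that the (8S,9R) diastereomer accompanies 16. The selenium electrophile or the departing tert-butyl cation may be consumed by the electron-rich furan. The epoxide may ionise in HFIP before selenium arrives and start a carbocyclisation.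
- Fallback (known reactions, no electrophilic selenium), setting out from 12 and returning at 18: catalytic camphorsulfonic acid in CH2Cl2 at 0 °C lets the ester carbonyl open the epoxide at C4 with inversion and loss of isobutene, giving (5S)-5-[(1R,4E,8E)-11-(furan-3-yl)-1-hydroxy-4,8-dimethylundeca-4,8-dien-1-yl]-5-methyloxolan-2-one F1. The C5 hydroxyl then directs a vanadium-catalysed epoxidation (VO(acac)2, t-BuOOH, benzene, rt) to the C8=C9 alkene alone, giving the (8S,9S)-epoxide (5S)-5-[(1R)-3-[(2S,3S)-3-[(3E)-6-(furan-3-yl)-3-methylhex-3-en-1-yl]-2-methyloxiran-2-yl]-1-hydroxypropyl]-5-methyloxolan-2-one F2, which is not isolated. On addition of acetic acid the hydroxyl opens it 5-exo at C8 with inversion; this Kishi-type sequence is known to favour 2,5-trans oxolanes from secondary bishomoallylic alcohols with a trisubstituted alkene. It should give the C9 alcohol (5S)-5-[(2R,5R)-5-[(1S,4E)-7-(furan-3-yl)-1-hydroxy-4-methylhept-4-en-1-yl]-5-methyloxolan-2-yl]-5-methyloxolan-2-one F3. Dehydration of F3 with the Burgess reagent (toluene, 60 °C, syn elimination of the sulfamate toward C10, the only neighbour with hydrogens) would give 18.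

Step 4 (allylic oxidation of the furanotriene).
- What may go wrong: incomplete site selectivity among three trisubstituted alkenes, over-oxidation to the enal, and attrition of the furan on prolonged exposure to the oxidant.
- Fallback, setting out from 1 and returning at 7: oxidise before the furan is present and carry the new hydroxyl through the coupling as a silyl ether. Acetylation of 1 (Ac2O, pyridine) gives (2E,6E)-farnesyl acetate F4, a substrate on which the SeO2/t-BuOOH oxidation of the terminal E methyl is established, giving (2E,6E,10E)-12-hydroxy-3,7,11-trimethyldodeca-2,6,10-trien-1-yl acetate F5. Silylation (TBSCl, imidazole, DMF) gives the silyl ether acetate F6, methanolysis (K2CO3, MeOH) gives (2E,6E,10E)-12-(tert-butyldimethylsilyloxy)-3,7,11-trimethyldodeca-2,6,10-trien-1-ol F7, and Appel bromination (CBr4, PPh3, CH2Cl2, 0 °C) gives the corresponding allylic bromide F8. Coupling of F8 with 5 under Li2CuCl4 catalysis as in step 3 gives the tert-butyldimethylsilyl ether of 7 F9, and TBAF in THF releases 7.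

Step 3 (Grignard formation and copper-catalysed coupling).
- What may go wrong: Wurtz-type dimerisation while the furylmethyl Grignard reagent forms, reaction of the furylmethyl metal through the ring 2-position, or SN2′ attack on the allylic bromide leading to the branched isomer.
- Fallback, setting out from 4 and 2 and returning at 6: sulfone alkylation in place of the organometallic coupling. Displacement of chloride in 4 with sodium benzenesulfinate (DMF, rt) gives 3-[(phenylsulfonyl)methyl]furan F10. Deprotonation (n-BuLi, THF, −78 °C) and alkylation with 2, a plain SN2 at the primary allylic carbon, gives 3-[(3E,7E)-4,8,12-trimethyl-1-(phenylsulfonyl)trideca-3,7,11-trien-1-yl]furan F11. Reductive desulfonylation (6% Na(Hg), Na2HPO4, MeOH–THF, −20 °C) removes the sulfonyl group from C15, which is not allylic, so no alkene can migrate, and gives 6.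

Further compounds
F1 | step 8 | (5S)-5-[(1R,4E,8E)-11-(furan-3-yl)-1-hydroxy-4,8-dimethylundeca-4,8-dien-1-yl]-5-methyloxolan-2-one | C/C(=C\CCc1ccoc1)CC/C=C(C)/CC[C@H]([C@]1(C)CCC(=O)O1)O
F2 | step 8 | (5S)-5-[(1R)-3-[(2S,3S)-3-[(3E)-6-(furan-3-yl)-3-methylhex-3-en-1-yl]-2-methyloxiran-2-yl]-1-hydroxypropyl]-5-methyloxolan-2-one | C/C(=C\CCc1ccoc1)CC[C@@H]1O[C@@]1(C)CC[C@H]([C@]2(C)CCC(=O)O2)O
F3 | step 8 | (5S)-5-[(2R,5R)-5-[(1S,4E)-7-(furan-3-yl)-1-hydroxy-4-methylhept-4-en-1-yl]-5-methyloxolan-2-yl]-5-methyloxolan-2-one | C/C(=C\CCc1ccoc1)CC[C@H](O)[C@@]1(C)CC[C@H]([C@]2(C)CCC(=O)O2)O1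
F4 | step 4 | (2E,6E)-farnesyl acetate | CC(C)=CCC/C(C)=C/CC/C(C)=C/COC(C)=O
F5 | step 4 | (2E,6E,10E)-12-hydroxy-3,7,11-trimethyldodeca-2,6,10-trien-1-yl acetate | OC/C(C)=C/CC/C(C)=C/CC/C(C)=C/COC(C)=O
F6 | step 4 | (2E,6E,10E)-12-(tert-butyldimethylsilyloxy)-3,7,11-trimethyldodeca-2,6,10-trien-1-yl acetate | CC(C)(C)[Si](C)(C)OC/C(C)=C/CC/C(C)=C/CC/C(C)=C/COC(C)=O
F7 | step 4 | (2E,6E,10E)-12-(tert-butyldimethylsilyloxy)-3,7,11-trimethyldodeca-2,6,10-trien-1-ol | CC(C)(C)[Si](C)(C)OC/C(C)=C/CC/C(C)=C/CC/C(C)=C/CO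
F8 | step 4 | (2E,6E,10E)-12-bromo-1-(tert-butyldimethylsilyloxy)-2,6,10-trimethyldodeca-2,6,10-triene | CC(C)(C)[Si](C)(C)OC/C(C)=C/CC/C(C)=C/CC/C(C)=C/CBr
F9 | step 4 | tert-butyldimethylsilyl ether of 7 | CC(C)(C)[Si](C)(C)OC/C(C)=C/CC/C(C)=C/CC/C(C)=C/CCc1ccoc1
F10 | step 3 | 3-[(phenylsulfonyl)methyl]furan | O=S(=O)(Cc1ccoc1)c1ccccc1
F11 | step 3 | 3-[(3E,7E)-4,8,12-trimethyl-1-(phenylsulfonyl)trideca-3,7,11-trien-1-yl]furan (racemic at C15) | CC(C)=CCC/C(C)=C/CC/C(C)=C/CC(c1ccoc1)S(=O)(=O)c1ccccc1
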